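## Retrosynthetic overview

1. Labdane numbering is used throughout (decalin C1–C10, side chain C11–C16, C17 = methyl on C8, C20 = methyl on C10). The acid is traced back to its tert-butyl ester, and the 7-en-6-one to a C5=C6 silyl enol ether with a C8=C9 double bond. Acid then unveils the ketone and moves C8=C9 into conjugation, placing H5 and H9 anti to the axial C20 methyl.
2. C12–C13 is cut by a B-alkyl Suzuki–Miyaura coupling between the 9-BBN adduct of a C9 vinyl group and an (E)-enol triflate that already carries CH2OAc and CO2tBu; this fixes the 13Z geometry.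
3. Ring B is cut through C7–C8 and C9–C10: a catalytic enantioselective Diels–Alder union of the 2-silyloxydiene C7=C6(OTBS)–C5=C10 (ring A intact, three steps from β-cyclocitral) with but-2-ynal (C17–C8≡C9–C11HO).
4. Enabling feature: ring B is a cyclohexenone whose C6 oxygen stands para to C9, and C8 and C9 carry nothing but C17 and C11. Ring B therefore maps onto a 2-oxygenated diene plus a two-carbon ynal whose formyl carbon becomes C11, and the C8=C9 bond left by the alkyne is the latent C7=C8 enone bond.
5. Ring order: ring A is bought, ring B is closed in the key step, no other ring is made.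

Key step: step 5

Assumption: in step 5 whichever enantiomer of the oxazaborolidinium catalyst delivers the drawn adduct is taken; the two are equally available, and a first run shows the sense of induction.

## Route

Step 1
Reactants: 1 β-cyclocitral (2,6,6-trimethylcyclohex-1-ene-1-carbaldehyde)
Product: 2 1-(2,6,6-trimethylcyclohex-1-en-1-yl)ethan-1-ol (racemic)
Conditions: MeLi, Et2O, −78 → 0 °C; then H2O
Reagents that add atoms: methyllithium, [Li]C
Why: Nucleophilic 1,2-addition of an organolithium to a non-enolisable aldehyde; the carbinol centre forms as a racemate, which does not matter because step 2 removes it.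

Step 2
Reactants: 2 1-(2,6,6-trimethylcyclohex-1-en-1-yl)ethan-1-ol
Product: 3 1-(2,6,6-trimethylcyclohex-1-en-1-yl)ethan-1-one
Conditions: Pr4N[RuO4] (5 mol %), NMO, 4 Å MS, CH2Cl2, rt
Reagents that add atoms: none
Why: Catalytic perruthenate oxidation with NMO as terminal oxidant should convert the secondary allylic alcohol into the ketone under neutral conditions, removing the only stereocentre.

Step 3
Reactants: 3 1-(2,6,6-trimethylcyclohex-1-en-1-yl)ethan-1-one
Product: 4 tert-butyl(dimethyl){[1-(2,6,6-trimethylcyclohex-1-en-1-yl)ethenyl]oxy}silane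
Conditions: TBSOTf, Et3N, CH2Cl2, 0 °C
Reagents that add atoms: tert-butyldimethylsilyl trifluoromethanesulfonate, CC(C)(C)[Si](C)(C)OS(=O)(=O)C(F)(F)F
Why: Soft enolisation with a silyl triflate and an amine (silyl enol ether formation) can only take a proton from the methyl group, because C5 has no hydrogen and the twisted acetyl group does not acidify the γ-positions, so the cross-conjugated 2-silyloxydiene should result; no stereocentre.

Step 4
Reactants: 5 but-2-yn-1-ol
Product: 6 but-2-ynal
Conditions: MnO2 (activated), CH2Cl2, rt; filtered, dried solution used directly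
Reagents that add atoms: none
Why: Heterogeneous MnO2 oxidation of a propargylic alcohol should stop cleanly at the volatile ynal; no stereocentre.

Step 5
Reactants: 4 tert-butyl(dimethyl){[1-(2,6,6-trimethylcyclohex-1-en-1-yl)ethenyl]oxy}silane; 6 but-2-ynal
Product: 7 (8aR)-4-{[tert-butyl(dimethyl)silyl]oxy}-2,5,5,8a-tetramethyl-3,5,6,7,8,8a-hexahydronaphthalene-1-carbaldehyde
Conditions: 3,3-diphenyl-1-(2-methylphenyl)tetrahydro-1H,3H-pyrrolo[1,2-c][1,3,2]oxazaborole (20 mol %; enantiomer chosen for the 8aR configuration of 7), Tf2NH (20 mol %), 4 Å MS, CH2Cl2, −78 → −40 °C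
Reagents that add atoms: none
Why: Proposed new method: the triflimide-activated oxazaborolidine binds the formyl oxygen of 6, lowers the LUMO of the C8≡C9 π bond conjugated to C=O, and lets the unhindered C7 methylene of 4 lead a concerted but strongly asynchronous [4+2] addition in which C7–C8 is advanced and C9–C10 then closes onto the silyloxyallyl-cation-like terminus (in the stepwise limit a Mukaiyama–Michael addition followed by 6-endo-trig closure of the allenolate carbon). The closest known reactions are the thermal Diels–Alder additions of 1-vinyl-2,6,6-trimethylcyclohexene to acetylenic dienophiles, which build drimane ring B with its C10 quaternary centre, and the chiral boron Lewis acid catalysed Diels–Alder reactions of ynals and ynones and of 2-silyloxydienes; new is their combination, enantiocontrol at a fully substituted diene terminus. Ring B is the only ring closed, by intermolecular six-membered cycloaddition across C7 and C10 of the diene. The single new stereocentre, quaternary C10, is set by the catalyst, which shields one face of the bound ynal so that only one enantiotopic face of the diene can stack on it in the para alignment. The step needs regioselectivity (C7 to C8, C10 to C9), secured by the 2-silyloxy group (largest HOMO coefficient at C7) and the formyl group (largest LUMO coefficient at C8) and reinforced by the dialkylated C10 terminus; chemoselectivity for C≡C over C=O, favoured by the bulky TBS group and the sterically undemanding linear alkyne; and enantioselectivity, which rests on the catalyst alone.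

Step 6
Reactants: 7 (8aR)-4-{[tert-butyl(dimethyl)silyl]oxy}-2,5,5,8a-tetramethyl-3,5,6,7,8,8a-hexahydronaphthalene-1-carbaldehyde
Product: 8 (8aS)-4-{[tert-butyl(dimethyl)silyl]oxy}-1-ethenyl-2,5,5,8a-tetramethyl-3,5,6,7,8,8a-hexahydronaphthalene
Conditions: Ph3PCH3Br, KOtBu, THF, 0 °C; then 7, −78 → 0 °C
Reagents that add atoms: methyltriphenylphosphonium bromide, C[P+](c1ccccc1)(c1ccccc1)c1ccccc1.[Br-]
Why: Wittig methylenation of a hindered enal of the β-cyclocitral type, with the silyl enol ether acting as base-stable protection of the C6 ketone; C10 is untouched (its descriptor changes only through the priority rules).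

Step 7
Reactants: 9 tert-butyl 4-chloro-3-oxobutanoate
Product: 10 tert-butyl 4-acetoxy-3-oxobutanoate
Conditions: KOAc, AcOH/DMF, 40 °C
Reagents that add atoms: potassium acetate, CC(=O)[O-].[K+]
Why: SN2 displacement of the activated α-chloroketone chloride by acetate, with acetic acid present to suppress enolate self-alkylation; no stereocentre.

Step 8
Reactants: 10 tert-butyl 4-acetoxy-3-oxobutanoate
Product: 11 tert-butyl (2E)-4-acetoxy-3-{[(trifluoromethyl)sulfonyl]oxy}but-2-enoate
Conditions: DBU, CH2Cl2, −78 °C; then Tf2O, −78 → −20 °C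
Reagents that add atoms: trifluoromethanesulfonic anhydride, O=S(=O)(OS(=O)(=O)C(F)(F)F)C(F)(F)F
Why: O-Triflation of the β-keto ester enolate formed with a non-chelating amidine base should go through the open enolate and place OTf trans to the ester, giving the (E)-enol triflate (metal-chelated enolates give Z); the geometry is to be confirmed by NOE before use.

Step 9
Reactants: 8 (8aS)-4-{[tert-butyl(dimethyl)silyl]oxy}-1-ethenyl-2,5,5,8a-tetramethyl-3,5,6,7,8,8a-hexahydronaphthalene; 11 tert-butyl (2E)-4-acetoxy-3-{[(trifluoromethyl)sulfonyl]oxy}but-2-enoate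
Product: 13 tert-butyl (2Z)-3-(acetoxymethyl)-5-[(8aS)-4-{[tert-butyl(dimethyl)silyl]oxy}-2,5,5,8a-tetramethyl-3,5,6,7,8,8a-hexahydronaphthalen-1-yl]pent-2-enoate, via alkyl-9-BBN borane 12 (not isolated)
Conditions: 9-BBN, THF, 0 °C → rt; then 11, PdCl2(dppf) (5 mol %), AsPh3 (10 mol %), K3PO4 (aq.), DMF, rt
Reagents that add atoms: 9-borabicyclo[3.3.1]nonane (9-BBN), B1C2CCCC1CCC2
Why: Anti-Markovnikov hydroboration should take only the monosubstituted alkene (the tetrasubstituted C8=C9 bond and the enol ether are inert) and gives borane 12, which carries the whole 9-BBN cage, and B-alkyl Suzuki–Miyaura coupling of 12 with the electron-poor enol triflate then proceeds with retention of alkene geometry and releases the boron cage as its borinic acid, so the chain enters trans to the ester and the 13Z acetoxy ester results, oxidative addition of zerovalent palladium into C–OTf being much faster than ionisation of the allylic acetate.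

Step 10
Reactants: 13 tert-butyl (2Z)-3-(acetoxymethyl)-5-[(8aS)-4-{[tert-butyl(dimethyl)silyl]oxy}-2,5,5,8a-tetramethyl-3,5,6,7,8,8a-hexahydronaphthalen-1-yl]pent-2-enoate
Product: 15 tert-butyl (2Z)-3-(acetoxymethyl)-5-[(1R,4aR,8aS)-2,5,5,8a-tetramethyl-4-oxo-1,4,4a,5,6,7,8,8a-octahydronaphthalen-1-yl]pent-2-enoate, via non-conjugated ketone 14 (not isolated)
Conditions: 1 M aq. HCl, THF, rt
Reagents that add atoms: none
Why: Acid hydrolysis of the silyl enol ether gives the 6-ketone with H5 delivered anti to the axial C20 methyl (and free to equilibrate to the trans ring fusion), and acid-catalysed enolisation towards C7 followed by γ-protonation of the dienol at C9, again anti to the axial C20 methyl, should move the strained tetrasubstituted C8=C9 bond into conjugation (known β,γ- to α,β-enone isomerisation); C9 is set kinetically and the conditions are kept mild so that it does not equilibrate.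

Step 11
Reactants: 15 tert-butyl (2Z)-3-(acetoxymethyl)-5-[(1R,4aR,8aS)-2,5,5,8a-tetramethyl-4-oxo-1,4,4a,5,6,7,8,8a-octahydronaphthalen-1-yl]pent-2-enoate
Product: 16 (2Z)-3-(acetoxymethyl)-5-[(1R,4aR,8aS)-2,5,5,8a-tetramethyl-4-oxo-1,4,4a,5,6,7,8,8a-octahydronaphthalen-1-yl]pent-2-enoic acid (CNP0145331.2)
Conditions: TFA, CH2Cl2, 0 °C → rt
Reagents that add atoms: none
Why: Acidolysis of the tert-butyl ester (E1 loss of isobutene) should leave the primary allylic acetate, the enone and the three ring stereocentres untouched.

## Compound list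

1 | β-cyclocitral (2,6,6-trimethylcyclohex-1-ene-1-carbaldehyde) | O=CC1=C(C)CCCC1(C)C | starting material
2 | 1-(2,6,6-trimethylcyclohex-1-en-1-yl)ethan-1-ol (racemic) | CC(O)C1=C(C)CCCC1(C)C | intermediate
3 | 1-(2,6,6-trimethylcyclohex-1-en-1-yl)ethan-1-one | CC(=O)C1=C(C)CCCC1(C)C | intermediate
4 | tert-butyl(dimethyl){[1-(2,6,6-trimethylcyclohex-1-en-1-yl)ethenyl]oxy}silane | C=C(O[Si](C)(C)C(C)(C)C)C1=C(C)CCCC1(C)C | intermediate
5 | but-2-yn-1-ol | CC#CCO | starting material
6 | but-2-ynal | CC#CC=O | intermediate
7 | (8aR)-4-{[tert-butyl(dimethyl)silyl]oxy}-2,5,5,8a-tetramethyl-3,5,6,7,8,8a-hexahydronaphthalene-1-carbaldehyde | O=CC1=C(C)CC(O[Si](C)(C)C(C)(C)C)=C2C(C)(C)CCC[C@@]12C | intermediate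
8 | (8aS)-4-{[tert-butyl(dimethyl)silyl]oxy}-1-ethenyl-2,5,5,8a-tetramethyl-3,5,6,7,8,8a-hexahydronaphthalene | C=CC1=C(C)CC(O[Si](C)(C)C(C)(C)C)=C2C(C)(C)CCC[C@@]12C | intermediate
9 | tert-butyl 4-chloro-3-oxobutanoate | CC(C)(C)OC(=O)CC(=O)CCl | starting material
10 | tert-butyl 4-acetoxy-3-oxobutanoate | CC(=O)OCC(=O)CC(=O)OC(C)(C)C | intermediate
11 | tert-butyl (2E)-4-acetoxy-3-{[(trifluoromethyl)sulfonyl]oxy}but-2-enoate | CC(=O)OC/C(OS(=O)(=O)C(F)(F)F)=C\C(=O)OC(C)(C)C | intermediate
12 | 9-{2-[(8aS)-4-{[tert-butyl(dimethyl)silyl]oxy}-2,5,5,8a-tetramethyl-3,5,6,7,8,8a-hexahydronaphthalen-1-yl]ethyl}-9-borabicyclo[3.3.1]nonane | B1(CCC3=C(C)CC(O[Si](C)(C)C(C)(C)C)=C4C(C)(C)CCC[C@@]34C)C2CCCC1CCC2 | intermediate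
13 | tert-butyl (2Z)-3-(acetoxymethyl)-5-[(8aS)-4-{[tert-butyl(dimethyl)silyl]oxy}-2,5,5,8a-tetramethyl-3,5,6,7,8,8a-hexahydronaphthalen-1-yl]pent-2-enoate | CC(=O)OC/C(=C\C(=O)OC(C)(C)C)CCC1=C(C)CC(O[Si](C)(C)C(C)(C)C)=C2C(C)(C)CCC[C@@]12C | intermediate
14 | tert-butyl (2Z)-3-(acetoxymethyl)-5-[(4aR,8aR)-2,5,5,8a-tetramethyl-4-oxo-3,4,4a,5,6,7,8,8a-octahydronaphthalen-1-yl]pent-2-enoate | CC(=O)OC/C(=C\C(=O)OC(C)(C)C)CCC1=C(C)CC(=O)[C@@H]2C(C)(C)CCC[C@@]12C | intermediate
15 | tert-butyl (2Z)-3-(acetoxymethyl)-5-[(1R,4aR,8aS)-2,5,5,8a-tetramethyl-4-oxo-1,4,4a,5,6,7,8,8a-octahydronaphthalen-1-yl]pent-2-enoate | CC(=O)OC/C(=C\C(=O)OC(C)(C)C)CC[C@@H]1C(C)=CC(=O)[C@@H]2C(C)(C)CCC[C@@]12C | intermediate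
16 | (2Z)-3-(acetoxymethyl)-5-[(1R,4aR,8aS)-2,5,5,8a-tetramethyl-4-oxo-1,4,4a,5,6,7,8,8a-octahydronaphthalen-1-yl]pent-2-enoic acid | CC(=O)OC/C(=C\C(=O)O)CC[C@@H]1C(C)=CC(=O)[C@@H]2C(C)(C)CCC[C@@]12C | target

## Step count and risks

Total step count: 11. Longest linear sequence: 8 (steps 1, 2, 3, 5, 6, 9, 10, 11).

Steps most likely to fail:

1. Step 5 (proposed new method). The C7 methylene may add 1,2 to the activated formyl group (aldol or hetero-cycloaddition pathway) or close onto C6 to a cyclobutene; the second bond formation at the fully substituted C10 may stall; or facial discrimination of the diene may be poor. The fallback uses known chemistry, sets out from 4 and 6 and comes back at 7. The uncatalysed thermal Diels–Alder reaction (toluene, 90 °C, sealed tube, BHT), the known reaction type for this diene class with acetylenic dienophiles, should give the racemic adduct, racemic 4-{[tert-butyl(dimethyl)silyl]oxy}-2,5,5,8a-tetramethyl-3,5,6,7,8,8a-hexahydronaphthalene-1-carbaldehyde F1. Reduction with i-Bu2AlH (CH2Cl2, −78 °C) gives the racemic allylic alcohol F2. Acylation with (1S)-camphanic chloride [(1S,4R)-4,7,7-trimethyl-3-oxo-2-oxabicyclo[2.2.1]heptane-1-carbonyl chloride; pyridine, DMAP] gives two diastereomeric esters that are separated by crystallisation or chromatography, and the (8aS)-configured camphanate F3 is kept. Methanolysis (K2CO3, MeOH, 0 °C) frees the (8aS)-alcohol F4, and MnO2 (CH2Cl2) oxidises it to 7.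

2. Step 10. Protonation at C9 may occur from the wrong face; C9 may equilibrate towards the epimer with a pseudo-axial side chain (favoured by allylic strain with the C17 methyl); or the double-bond shift may stay incomplete. The fallback sets out from 13 and comes back at 15, and separates the two events. Buffered HF·pyridine (THF, 0 °C) cleaves the silyl enol ether and stops at the non-conjugated ketone 14, which is isolated. RhCl3·3H2O (5 mol %) in EtOH at 60 °C then moves the double bond by a metal hydride addition–elimination, which delivers hydrogen to C9 suprafacially from the less hindered face, anti to the C20 methyl. No new compound is made on this way (none, F0).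

3. Step 9. Zerovalent palladium may ionise the allylic acetate of 11 or of 13; the alkylpalladium intermediate may lose a β-hydride; or the enol triflate geometry may erode. The fallback sets out from 8 (through borane 12, made as in step 9) and comes back at 13, and replaces the cross-coupling by a copper-catalysed syn-hydroalkylation of an ynoate. tert-Butyl propiolate is hydroxymethylated (LiN(SiMe3)2, paraformaldehyde, THF, −78 °C) to tert-butyl 4-hydroxybut-2-ynoate F5 and acetylated (Ac2O, pyridine) to tert-butyl 4-acetoxybut-2-ynoate F6. Borane 12 is then added across F6 (CuOAc 5 mol %, P(OPh)3, catalytic KOtBu, t-BuOH, 1,4-dioxane, rt). Syn carbocupration followed by protonation places the alkyl chain and the new hydrogen on the same side, that is, the chain trans to the ester, which is 13.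

## Further compounds

F1 | step 5 | racemic 4-{[tert-butyl(dimethyl)silyl]oxy}-2,5,5,8a-tetramethyl-3,5,6,7,8,8a-hexahydronaphthalene-1-carbaldehyde | O=CC1=C(C)CC(O[Si](C)(C)C(C)(C)C)=C2C(C)(C)CCCC12C
F2 | step 5 | racemic (4-{[tert-butyl(dimethyl)silyl]oxy}-2,5,5,8a-tetramethyl-3,5,6,7,8,8a-hexahydronaphthalen-1-yl)methanol | OCC1=C(C)CC(O[Si](C)(C)C(C)(C)C)=C2C(C)(C)CCCC12C
F3 | step 5 | [(8aS)-4-{[tert-butyl(dimethyl)silyl]oxy}-2,5,5,8a-tetramethyl-3,5,6,7,8,8a-hexahydronaphthalen-1-yl]methyl (1S,4R)-4,7,7-trimethyl-3-oxo-2-oxabicyclo[2.2.1]heptane-1-carboxylate | O=C(OCC1=C(C)CC(O[Si](C)(C)C(C)(C)C)=C2C(C)(C)CCC[C@@]12C)[C@@]12CC[C@@](C)(C(=O)O1)C2(C)C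
F4 | step 5 | [(8aS)-4-{[tert-butyl(dimethyl)silyl]oxy}-2,5,5,8a-tetramethyl-3,5,6,7,8,8a-hexahydronaphthalen-1-yl]methanol | OCC1=C(C)CC(O[Si](C)(C)C(C)(C)C)=C2C(C)(C)CCC[C@@]12C
F0 | step 10 | none | none
F5 | step 9 | tert-butyl 4-hydroxybut-2-ynoate | OCC#CC(=O)OC(C)(C)C
F6 | step 9 | tert-butyl 4-acetoxybut-2-ynoate | CC(=O)OCC#CC(=O)OC(C)(C)C
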